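The readings come from a simulation on assumed constants, and the scatter is random.

Start from a one-step world: Z becomes J, and J can rise by what Z still holds, no further. Flask elm is the flask asked about, followed to 300 min; larch is an earlier run at 96 °C.

| flask | Z | temperature | remark | time |
|---|---|---|---|---|
| elm | 2 M | 90 °C | the very flask that is asked about, followed so far |  |
| larch | 2 M | 96 °C | run made earlier |  |
| flask | 2.0 M | 90 °C |  | 6.0 h |

- elm (time / min: J / %, Z / %): 40.0: 58.6, 10.0; 90.0: 67.5, 1.3; 180: 68.6, 0; 300: 70.0, 0
- larch (time / min: J / %, Z / %): 40.0: 67.0, 2.3; 90.0: 70.9, 0.6; 180: 70.6, 0.1; 300: 71.0, 1.8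

(each reading ± 1 percentage point)

- zeta: change nothing and wait 6.0 h more
- epsilon: at 6.0 h take out 90% of the J then present, then wait 6.0 h
- beta: at 6.0 h raise the temperature by 10 K, then wait 6.0 h

- removed J is counted in
- the analysis behind the earlier runs scatters by 1 percentage point, standard deviation

* J, in percent of the Z first charged, at 6.0 h
* which option adds most J ("none" when 2 percentage points or less is all one gets) (zeta / epsilon / beta / none)
* J present, with what was taken out counted in, in percent of the Z first charged, after epsilon
* J present, with what was taken out counted in, in percent of the Z first charged, after beta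

Take two extremes. In the first, kinetic control, Z splits into J and a dead by-product, and J stops when [Z] stops falling. In the second, thermodynamic control, J stands in balance with a pool holding the missing share, so J taken out is refilled and heat shifts the balance.

The elm readings place the flask between them. Of the Z spent by 40.0 min, J holds 65.1%. Of the Z spent from there to 90.0 min, J holds 102%, a reading with its scatter, so the share reads higher late than early. A balance struck at once gives one share, but a balance that lags can also read like this. So it is my judgement, not a proof, that puts the flask close to the first extreme, with a loss that needs high [Z] and ends early.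

From the same fall I read 17.0 min as the tail half-life of [Z], the time in which Z halves once the early loss is over. From 90.0 min to 6.0 h, 15.9 such half-lives pass. By this estimate that leaves <0.001% of the charge, less than the margin of 2 percentage points. So I expect J near 69.3%, the same after each option, and the answer none.

The forecast gives 70.3% now, 88.5% after epsilon and 71% after beta, picks epsilon and says “Waiting does nothing”, so it parts from my reckoning on epsilon.

The flask gives 69.2%, then 69.2% after epsilon and 69.2% after beta, so the best is none: zeta adds 0 points, epsilon 0 points, beta 0 points.

    Z + L → X (k = 0.110 M⁻¹ min⁻¹, Ea = 60.0 kJ mol⁻¹)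
    Z → J (k = 0.0390 min⁻¹, Ea = 111 kJ mol⁻¹)
    L → D (k = 0.00780 min⁻¹, Ea = 110 kJ mol⁻¹)
    2 Z → L (k = 0.00670 M⁻¹ min⁻¹, Ea = 98.0 kJ mol⁻¹)
    (constants at 90 °C)

Take the path from two Z to L away, and J in this flask reaches >99.9% instead of 69.2%. The half-life carries on: from the reading at 90.0 min it gives 0.0330% of Z at 180 min, and this flask holds 0.0362%. In the flask left until 4.0 h, 8.82 half-lives have passed since that reading, Z stands at 0%, and J stands at 69.2%.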